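I wanted to know which flask ends with more target, red or violet, and by how much.

- which of the two ends with the higher amount of target, in percent of the substrate charged ("neither" if they lie within 2 percentage points) (red / violet / neither)
- target at the end, in percent of the substrate charged, red
- target at the end, in percent of the substrate charged, violet

| setting | south-west | north | north-east | red | violet |
|---|---|---|---|---|---|
| substrate | 0.18 M | 0.67 M | 0.47 M | 0.47 M | 0.15 M |
| reagent | 0.376 M | 0.376 M | 0.376 M | 0.376 M | 0.376 M |
| precatalyst | 12 mM | 12 mM | 17 mM | 12 mM | 40 mM |
| remark | run made earlier | run made earlier | run made earlier |  |  |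
| time |  |  |  | 2.5 d | 1.5 d |

- south-west (time / d: target / %, substrate / %): 0.333: 0.2, 99.9; 0.833: 3.9, 95.1; 1.67: 14.1, 85.2; 2.50: 27.6, 71.0
- north (time / d: target / %, substrate / %): 0.333: 0, 99.7; 0.833: 1.2, 98.6; 1.67: 5.9, 94.9; 2.50: 10.1, 89.0
- north-east (time / d: target / %, substrate / %): 0.625: 1.3, 98.9; 1.25: 5.5, 93.1; 2.08: 13.9, 84.0; 2.50: 18.7, 80.7

(standard deviation of a reading: 0.5 percentage points)

- what is said of target includes crystals
- crystals is a solid; its amount is given per volume of the solution
- what was read earlier has a scatter of 0.5 percentage points, one standard deviation
- on the list of suspects stand: reagent + free catalyst -> catalyst intermediate A; catalyst intermediate A -> catalyst intermediate B; substrate + catalyst intermediate B -> catalyst intermediate C; catalyst intermediate C -> free catalyst + target; precatalyst <-> free catalyst; crystals <-> target; free catalyst + target -> free catalyst + over-reaction product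

I worked in logarithms and in molar target. At the last reading the south-west run held 0.0497 M and the north run 0.0677 M. That is a factor of 1.36 for a substrate charge 3.72 times as large, so target rose less than the charge. I called K the [substrate] at which the rate reaches 0.5 of its ceiling, an apparent Michaelis constant, and read it from these two runs as 0.103 M. The substrate factor is then [substrate]/(K + [substrate]).

Red has the south-west catalyst charge, so I scaled south-west by the ratio of factors and got 0.0640 M, or 13.6%. The north-east run held 0.0879 M at that substrate charge. Set against south-west scaled in the same way, it gave an order in precatalyst of 0.909.

Between its readings at 0.833 d and 1.67 d, south-west target grew as time to the power 1.85. So south-west stood at 0.0208 M at violet's end time. Scaling by precatalyst and by the factors at the charges gave violet 0.0579 M, or 38.6%.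

The weak link was the charge itself. That estimate put violet's [substrate] at 0.0921 M at the end, lower than the charge. I reforged the link with mean levels, between charge and estimated end, of 0.121 M for violet and 0.170 M for south-west. I committed to 36.0% for violet, higher than red.

The forecast also chose violet, with 13.2% for red and 45% for violet, saying “substrate depletion trims this”. Its violet number stood higher than mine.

The flask gave violet, with red at 13.9% and violet at 38.0%.

    reagent + free catalyst → catalyst intermediate A (k = 6.95 M⁻¹ h⁻¹)
    catalyst intermediate A → catalyst intermediate B (k = 2.01 h⁻¹)
    substrate + catalyst intermediate B → catalyst intermediate C (k = 3.75 M⁻¹ h⁻¹)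
    catalyst intermediate C → free catalyst + target (k = 0.578 h⁻¹)
    precatalyst ⇌ free catalyst (K = 0.459, k = 0.0148 h⁻¹)
    crystals ⇌ target, rate k6*(cs6 - [target]) while solid is left; crystals form when [target] > cs6 (solubility = 0.420 M, k = 0.124 h⁻¹)
    free catalyst + target → free catalyst + over-reaction product (k = 1.57 M⁻¹ h⁻¹)

In red, by its own step alone, catalyst intermediate B had a half-life of 0.39 h against the charged substrate, and catalyst intermediate C a longer one, 1.2 h, on its way to free catalyst and target. At the end, red held 26.8% of its catalyst as catalyst intermediate C and 10.5% as catalyst intermediate B. Red's final [substrate], 0.400 M, stood above my reading of K, and violet's, 0.0871 M, below it. For a neighbour of violet charged with 0.060 M of substrate, I scaled violet's target by the factors at each flask's mean of charge and end, which gave 52.4%, and that neighbour ended at 51.7%.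

(The numbers in the tables were generated by integration from invented constants; the scatter is artificial.)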